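Ring B is grown on the finished oxane instead of being carried in. Its adjacent oxygens at B3, B4 and B5, with a methyl group on B5 alone, match the two ester oxygens and one carbonyl of dibenzyl squarate. Cross-coupling joins the chlorine-bearing carbon of a squarate-derived cyclobutenone to the tin-bearing vinyl carbon on oxane C6 (bond B1–B2). Heating then opens the strained ring to a dienylketene that closes bond B5–B6 and aromatises, so B5 emerges as the only free phenol. The precursor is the all-cis 2,4,6-trisubstituted oxane carrying a 1-(tributylstannyl)vinyl group at C6, a silyl ether at C4 and O-benzylated ring A.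

Key step: step 15

Numbering: oxane O1, C2 (ring A side chain), C3, C4 (oxygen), C5, C6 (ring B); ring B runs from B1 (on C6) to B6. Bn = benzyl, TBS = tert-butyldimethylsilyl.
Assumption: Mo(CO)3(CNtBu)3 is made beforehand from Mo(CO)6 and tert-butyl isocyanide and counts as a catalyst, not as a step.

Step 1
Reactants: 1 3-(4-hydroxy-3-methoxyphenyl)propanoic acid
Product: 2 3-[4-(benzyloxy)-3-methoxyphenyl]propanoic acid
Conditions: BnBr, KOH, EtOH/H2O, reflux; then aq HCl
Reagents that add atoms: benzyl bromide, BrCc1ccccc1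
Why: Williamson ether synthesis on the phenoxide–carboxylate dianion, in which the phenoxide is the better nucleophile and any benzyl ester that forms is saponified again in the hot alkaline medium, so only the ether survives the acidic work-up.

Step 2
Reactants: 2 3-[4-(benzyloxy)-3-methoxyphenyl]propanoic acid; 3 potassium methyl malonate
Product: 5 methyl 5-[4-(benzyloxy)-3-methoxyphenyl]-3-oxopentanoate, via acyl imidazolide 4 (not isolated)
Conditions: 1,1'-carbonyldiimidazole, THF, rt; then 3, MgCl2, Et3N, MeCN, rt; aq HCl work-up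
Reagents that add atoms: 1,1'-carbonyldiimidazole, O=C(n1ccnc1)n1ccnc1 (imidazolyl group of 4 only)
Why: Masamune–Brooks homologation, in which imidazolide 4 acylates the magnesium enolate of the malonate half-ester and the adduct loses CO2 on work-up, a mild C-acylation that leaves the aryl benzyl ether alone.

Step 3
Reactants: 5 methyl 5-[4-(benzyloxy)-3-methoxyphenyl]-3-oxopentanoate
Product: 6 methyl (3S)-5-[4-(benzyloxy)-3-methoxyphenyl]-3-hydroxypentanoate
Conditions: H2 (10 atm), RuCl2[(S)-BINAP] (0.5 mol %), MeOH, 60 °C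
Reagents that add atoms: none
Why: Noyori asymmetric hydrogenation of a β-keto ester, in which chelation of ketone and ester oxygens to the (S)-BINAP–ruthenium hydride exposes one carbonyl face and sets the carbinol carbon (later oxane C2) as S, while this homogeneous catalyst does not hydrogenolyse aryl benzyl ethers.

Step 4
Reactants: 6 methyl (3S)-5-[4-(benzyloxy)-3-methoxyphenyl]-3-hydroxypentanoate; 7 tert-butyl acetate
Product: 9 tert-butyl (5S)-7-[4-(benzyloxy)-3-methoxyphenyl]-5-hydroxy-3-oxoheptanoate, via lithium enolate 8 (not isolated)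
Conditions: 7 (4 equiv), LiN(iPr)2 (4.2 equiv), THF, −78 °C; then 6, −78 to −10 °C; AcOH quench
Reagents that add atoms: lithium diisopropylamide, [Li+].CC(C)[N-]C(C)C (lithium of 8 only)
Why: Crossed Claisen condensation, in which an excess of the hindered, slowly self-condensing enolate 8 first deprotonates the hydroxyl group and then attacks the methyl ester, and the product rests as its enolate until the quench, so the carbinol centre is not touched.

Step 5
Reactants: 9 tert-butyl (5S)-7-[4-(benzyloxy)-3-methoxyphenyl]-5-hydroxy-3-oxoheptanoate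
Product: 10 tert-butyl (3R,5S)-7-[4-(benzyloxy)-3-methoxyphenyl]-3,5-dihydroxyheptanoate (anti diol)
Conditions: Me4NBH(OAc)3, MeCN/AcOH 1:1, −30 °C
Reagents that add atoms: none
Why: Evans–Saksena reduction, in which the C5 hydroxyl displaces an acetate on boron and the tethered hydride is delivered through a chair-like six-membered transition state, setting C3 (later oxane C4) as R, anti to C5.

Step 6
Reactants: 10 tert-butyl (3R,5S)-7-[4-(benzyloxy)-3-methoxyphenyl]-3,5-dihydroxyheptanoate
Product: 12 (4R,6S)-6-{2-[4-(benzyloxy)-3-methoxyphenyl]ethyl}-4-hydroxyoxan-2-one (cis lactone), via dihydroxy acid 11 (not isolated)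
Conditions: CF3CO2H/CH2Cl2 1:9, 0 °C to rt; aq NaHCO3 wash
Reagents that add atoms: none
Why: Acidolysis of the tert-butyl ester followed by spontaneous δ-lactonisation of 11 through the C5 hydroxyl, which turns the anti diol into the cis lactone with both substituents equatorial, breaks no bond at a stereocentre, and exposes the aryl benzyl ether only briefly to dilute acid.

Step 7
Reactants: 12 (4R,6S)-6-{2-[4-(benzyloxy)-3-methoxyphenyl]ethyl}-4-hydroxyoxan-2-one
Product: 13 (4R,6S)-6-{2-[4-(benzyloxy)-3-methoxyphenyl]ethyl}-4-[(tert-butyldimethylsilyl)oxy]oxan-2-one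
Conditions: TBSCl, imidazole, DMF, rt
Reagents that add atoms: tert-butyldimethylsilyl chloride, CC(C)(C)[Si](C)(C)Cl
Why: Standard silylation of a secondary alcohol, with imidazole as a base too weak to trigger β-elimination of the β-oxygenated lactone.

Step 8
Reactants: 13 (4R,6S)-6-{2-[4-(benzyloxy)-3-methoxyphenyl]ethyl}-4-[(tert-butyldimethylsilyl)oxy]oxan-2-one; 14 trimethylsilylacetylene
Product: 16 (4R,6S)-6-{2-[4-(benzyloxy)-3-methoxyphenyl]ethyl}-4-[(tert-butyldimethylsilyl)oxy]-2-[(trimethylsilyl)ethynyl]oxan-2-ol (anomer mixture), via lithium acetylide 15 (not isolated)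
Conditions: 14, n-BuLi, THF, −78 °C; then 13, −78 °C; AcOH quench at −78 °C
Reagents that add atoms: n-butyllithium, [Li]CCCC (lithium of 15 only)
Why: 1,2-Addition of a lithium acetylide to a δ-lactone as practised in C-glycoside synthesis, where at −78 °C the tetrahedral alkoxide does not collapse (one addition only) and the weakly basic acetylide adds faster than it enolises the lactone; the new anomeric centre is erased in step 9.

Step 9
Reactants: 16 (4R,6S)-6-{2-[4-(benzyloxy)-3-methoxyphenyl]ethyl}-4-[(tert-butyldimethylsilyl)oxy]-2-[(trimethylsilyl)ethynyl]oxan-2-ol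
Product: 18 (2S,4R,6S)-2-{2-[4-(benzyloxy)-3-methoxyphenyl]ethyl}-4-[(tert-butyldimethylsilyl)oxy]-6-[(trimethylsilyl)ethynyl]oxane (all-cis), via oxocarbenium ion 17 (not isolated)
Conditions: Et3SiH, BF3·OEt2, CH2Cl2/MeCN, −78 to −30 °C; aq NaHCO3
Reagents that add atoms: none
Why: Lewis-acid-mediated silane reduction of a lactol, in which BF3·OEt2 ionises 16 to the alkyne-conjugated oxocarbenium ion 17, whose half-chair keeps the C2 side chain and the C4 silyloxy group pseudo-equatorial, and the stereoelectronically preferred axial hydride delivery places the alkynyl group equatorial and sets C6 as S, cis to C2 and C4.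

Step 10
Reactants: 18 (2S,4R,6S)-2-{2-[4-(benzyloxy)-3-methoxyphenyl]ethyl}-4-[(tert-butyldimethylsilyl)oxy]-6-[(trimethylsilyl)ethynyl]oxane
Product: 19 (2S,4R,6S)-2-{2-[4-(benzyloxy)-3-methoxyphenyl]ethyl}-4-[(tert-butyldimethylsilyl)oxy]-6-ethynyloxane
Conditions: K2CO3 (cat.), MeOH, rt
Reagents that add atoms: none
Why: Base-catalysed methanolysis (protodesilylation) of the alkynyl C–Si bond, which is far more labile than the secondary silyl ether.

Step 11
Reactants: 19 (2S,4R,6S)-2-{2-[4-(benzyloxy)-3-methoxyphenyl]ethyl}-4-[(tert-butyldimethylsilyl)oxy]-6-ethynyloxane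
Product: 20 (2S,4R,6S)-2-{2-[4-(benzyloxy)-3-methoxyphenyl]ethyl}-4-[(tert-butyldimethylsilyl)oxy]-6-[1-(tributylstannyl)ethenyl]oxane
Conditions: Bu3SnH, Mo(CO)3(CNtBu)3 (2 mol %), hydroquinone (cat.), THF, 55 °C; chromatography on Et3N-deactivated silica
Reagents that add atoms: tributyltin hydride, CCCC[SnH](CCCC)CCCC
Why: Molybdenum-catalysed syn hydrostannation of a terminal propargylic ether, a substrate class for which the bulky isonitrile ligands and the inductive pull of the adjacent C6–O1 bond steer tin to the internal carbon, while hydroquinone suppresses the radical chain that would put tin at the terminus.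

Step 12
Reactants: 21 squaric acid
Product: 22 3,4-bis(benzyloxy)cyclobut-3-ene-1,2-dione (dibenzyl squarate)
Conditions: BnOH, toluene, reflux, Dean–Stark trap
Reagents that add atoms: benzyl alcohol, OCc1ccccc1
Why: Azeotropic Fischer-type esterification, in which squaric acid, a strong vinylogous acid, catalyses its own conversion to the diester once water is removed.

Step 13
Reactants: 22 3,4-bis(benzyloxy)cyclobut-3-ene-1,2-dione
Product: 23 2,3-bis(benzyloxy)-4-hydroxycyclobut-2-en-1-one (racemic)
Conditions: LiAlH(OtBu)3, THF, −78 to −20 °C; pH 7 buffer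
Reagents that add atoms: none
Why: Chemoselective 1,2-reduction of one carbonyl of a dialkyl squarate with a bulky mild hydride, where the alkoxide formed deactivates the second carbonyl and the neutral quench avoids acid-induced loss of benzyl alcohol; the new centre is racemic and disappears in step 15.

Step 14
Reactants: 23 2,3-bis(benzyloxy)-4-hydroxycyclobut-2-en-1-one
Product: 24 2,3-bis(benzyloxy)-4-chlorocyclobut-2-en-1-one (racemic)
Conditions: PPh3, CCl4, CH2Cl2, 0 °C to rt; short neutral silica plug, used at once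
Reagents that add atoms: tetrachloromethane, ClC(Cl)(Cl)Cl
Why: Appel reaction, in which chloride displaces the alkoxyphosphonium group at a carbon activated as both allylic and α-keto under neutral conditions, so the acid-labile bis(enol ether) never meets HCl.

Step 15
Reactants: 20 (2S,4R,6S)-2-{2-[4-(benzyloxy)-3-methoxyphenyl]ethyl}-4-[(tert-butyldimethylsilyl)oxy]-6-[1-(tributylstannyl)ethenyl]oxane; 24 2,3-bis(benzyloxy)-4-chlorocyclobut-2-en-1-one
Product: 28 (2S,4R,6S)-6-[3,4-bis(benzyloxy)-5-hydroxyphenyl]-2-{2-[4-(benzyloxy)-3-methoxyphenyl]ethyl}-4-[(tert-butyldimethylsilyl)oxy]oxane, via alkenylcyclobutenone 25 (not isolated), via dienylketene 26 (not isolated), via cyclohexadienone 27 (not isolated)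
Conditions: 24 (1.5 equiv), Pd2(dba)3 (2.5 mol %), tri(2-furyl)phosphine (10 mol %), degassed dilute 1,4-dioxane, 50 °C; then 100 °C
Reagents that add atoms: none
Why: Zerovalent palladium inserts into the C–Cl bond of 24, which is activated as both allylic and α-keto and offers no β-hydrogen, the alkenyl group of 20 is handed over from tin, and reductive elimination at the former CHCl carbon gives 25 and with it bond B1–B2; this is the Stille coupling known for 4-chlorocyclobutenones and alkenylstannanes, applied here to a dialkoxy chloride and a branched stannane. At 100 °C the strained four-membered ring of 25 opens in a conrotatory four-electron process, and because the opening is reversible the unproductive outward rotamer falls back to 25 while isomer 26, with vinyl group and ketene on the same side of the new double bond, is drained forward. Ring B then closes by a disrotatory six-electron electrocyclisation that joins the ketene carbon to the CH2 terminus (bond B5–B6) to give dienone 27, and enolisation delivers phenol 28. No stereocentre is made: the single centre of racemic 24 ends as arene CH B2, and C2, C4 and C6 are spectators because the medium is neutral and the carbon attached to C6 stays sp2 from 20 to 28. The step needs ipso rather than cine transfer of the hindered alkenyl group and bond formation at C4 rather than C2 of the cyclobutenonyl–palladium unit, which the weakly donating furylphosphine (fast transmetallation) and the fully substituted, benzyloxy-bearing C2 should secure, after which the arene pattern follows from connectivity alone (tin carbon = B1, carbonyl carbon = B5). Pd2(dba)3 is preferred to a divalent palladium salt so that none of the valuable stannane is consumed in generating the catalyst, and the cheap chloride is taken in excess.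

Step 16
Reactants: 28 (2S,4R,6S)-6-[3,4-bis(benzyloxy)-5-hydroxyphenyl]-2-{2-[4-(benzyloxy)-3-methoxyphenyl]ethyl}-4-[(tert-butyldimethylsilyl)oxy]oxane
Product: 29 (2S,4R,6S)-6-[3,4-bis(benzyloxy)-5-methoxyphenyl]-2-{2-[4-(benzyloxy)-3-methoxyphenyl]ethyl}-4-[(tert-butyldimethylsilyl)oxy]oxane
Conditions: MeI, K2CO3, acetone, 50 °C
Reagents that add atoms: iodomethane, CI
Why: Williamson methylation of the single free phenol at B5, which needs no site selectivity because every other oxygen is masked.

Step 17
Reactants: 29 (2S,4R,6S)-6-[3,4-bis(benzyloxy)-5-methoxyphenyl]-2-{2-[4-(benzyloxy)-3-methoxyphenyl]ethyl}-4-[(tert-butyldimethylsilyl)oxy]oxane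
Product: 30 (2S,4R,6S)-2-[3,4-bis(benzyloxy)-5-methoxyphenyl]-6-{2-[4-(benzyloxy)-3-methoxyphenyl]ethyl}oxan-4-ol
Conditions: Bu4NF, THF, rt
Reagents that add atoms: none
Why: Fluoride-induced cleavage of the silyl ether, driven by the strong Si–F bond, to which benzyl ethers, methyl ethers and the three stereocentres are inert.

Step 18
Reactants: 30 (2S,4R,6S)-2-[3,4-bis(benzyloxy)-5-methoxyphenyl]-6-{2-[4-(benzyloxy)-3-methoxyphenyl]ethyl}oxan-4-ol
Product: 31 5-[(2S,4R,6S)-4-hydroxy-6-[2-(4-hydroxy-3-methoxyphenyl)ethyl]oxan-2-yl]-3-methoxybenzene-1,2-diol (target)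
Conditions: H2 (1 atm), 10% Pd/C, EtOAc/EtOH, rt, stopped when the third benzyl group is gone
Reagents that add atoms: none
Why: Catalytic hydrogenolysis of three aryl benzyl ethers, which under neutral conditions at 1 atm are cleaved much faster than the cyclic benzylic C6–O1 bond, so the oxane and its stereocentres should stay intact.

Compound list
1 | 3-(4-hydroxy-3-methoxyphenyl)propanoic acid | COc1cc(CCC(=O)O)ccc1O | starting material
2 | 3-[4-(benzyloxy)-3-methoxyphenyl]propanoic acid | COc1cc(CCC(=O)O)ccc1OCc1ccccc1 | intermediate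
3 | potassium methyl malonate | COC(=O)CC(=O)[O-].[K+] | starting material
4 | 1-{3-[4-(benzyloxy)-3-methoxyphenyl]propanoyl}imidazole (not isolated) | COc1cc(CCC(=O)n2ccnc2)ccc1OCc1ccccc1 | intermediate
5 | methyl 5-[4-(benzyloxy)-3-methoxyphenyl]-3-oxopentanoate | COc1cc(CCC(=O)CC(=O)OC)ccc1OCc1ccccc1 | intermediate
6 | methyl (3S)-5-[4-(benzyloxy)-3-methoxyphenyl]-3-hydroxypentanoate | COc1cc(CC[C@H](O)CC(=O)OC)ccc1OCc1ccccc1 | intermediate
7 | tert-butyl acetate | CC(=O)OC(C)(C)C | starting material
8 | lithium enolate of tert-butyl acetate (not isolated) | [Li+].C=C([O-])OC(C)(C)C | intermediate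
9 | tert-butyl (5S)-7-[4-(benzyloxy)-3-methoxyphenyl]-5-hydroxy-3-oxoheptanoate | COc1cc(CC[C@H](O)CC(=O)CC(=O)OC(C)(C)C)ccc1OCc1ccccc1 | intermediate
10 | tert-butyl (3R,5S)-7-[4-(benzyloxy)-3-methoxyphenyl]-3,5-dihydroxyheptanoate | COc1cc(CC[C@H](O)C[C@@H](O)CC(=O)OC(C)(C)C)ccc1OCc1ccccc1 | intermediate
11 | (3R,5S)-7-[4-(benzyloxy)-3-methoxyphenyl]-3,5-dihydroxyheptanoic acid (not isolated) | COc1cc(CC[C@H](O)C[C@@H](O)CC(=O)O)ccc1OCc1ccccc1 | intermediate
12 | (4R,6S)-6-{2-[4-(benzyloxy)-3-methoxyphenyl]ethyl}-4-hydroxyoxan-2-one | COc1cc(CC[C@H]2C[C@@H](O)CC(=O)O2)ccc1OCc1ccccc1 | intermediate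
13 | (4R,6S)-6-{2-[4-(benzyloxy)-3-methoxyphenyl]ethyl}-4-[(tert-butyldimethylsilyl)oxy]oxan-2-one | COc1cc(CC[C@H]2C[C@@H](O[Si](C)(C)C(C)(C)C)CC(=O)O2)ccc1OCc1ccccc1 | intermediate
14 | trimethylsilylacetylene | C#C[Si](C)(C)C | starting material
15 | lithium (trimethylsilyl)acetylide (not isolated) | [Li+].[C-]#C[Si](C)(C)C | intermediate
16 | (4R,6S)-6-{2-[4-(benzyloxy)-3-methoxyphenyl]ethyl}-4-[(tert-butyldimethylsilyl)oxy]-2-[(trimethylsilyl)ethynyl]oxan-2-ol, anomer mixture | COc1cc(CC[C@H]2C[C@@H](O[Si](C)(C)C(C)(C)C)CC(O)(C#C[Si](C)(C)C)O2)ccc1OCc1ccccc1 | intermediate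
17 | oxocarbenium ion from 16, C6=O1 cation bearing the silylalkynyl group (not isolated) | COc1cc(CC[C@H]2C[C@@H](O[Si](C)(C)C(C)(C)C)CC(C#C[Si](C)(C)C)=[O+]2)ccc1OCc1ccccc1 | intermediate
18 | (2S,4R,6S)-2-{2-[4-(benzyloxy)-3-methoxyphenyl]ethyl}-4-[(tert-butyldimethylsilyl)oxy]-6-[(trimethylsilyl)ethynyl]oxane | COc1cc(CC[C@H]2C[C@@H](O[Si](C)(C)C(C)(C)C)C[C@@H](C#C[Si](C)(C)C)O2)ccc1OCc1ccccc1 | intermediate
19 | (2S,4R,6S)-2-{2-[4-(benzyloxy)-3-methoxyphenyl]ethyl}-4-[(tert-butyldimethylsilyl)oxy]-6-ethynyloxane | COc1cc(CC[C@H]2C[C@@H](O[Si](C)(C)C(C)(C)C)C[C@@H](C#C)O2)ccc1OCc1ccccc1 | intermediate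
20 | (2S,4R,6S)-2-{2-[4-(benzyloxy)-3-methoxyphenyl]ethyl}-4-[(tert-butyldimethylsilyl)oxy]-6-[1-(tributylstannyl)ethenyl]oxane | COc1cc(CC[C@H]2C[C@@H](O[Si](C)(C)C(C)(C)C)C[C@@H](C(=C)[Sn](CCCC)(CCCC)CCCC)O2)ccc1OCc1ccccc1 | intermediate
21 | squaric acid | O=C1C(=O)C(O)=C1O | starting material
22 | 3,4-bis(benzyloxy)cyclobut-3-ene-1,2-dione | O=C1C(=O)C(OCc2ccccc2)=C1OCc1ccccc1 | intermediate
23 | 2,3-bis(benzyloxy)-4-hydroxycyclobut-2-en-1-one, racemic | O=C1C(OCc2ccccc2)=C(OCc2ccccc2)C1O | intermediate
24 | 2,3-bis(benzyloxy)-4-chlorocyclobut-2-en-1-one, racemic | O=C1C(OCc2ccccc2)=C(OCc2ccccc2)C1Cl | intermediate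
25 | oxane 20 with the tin replaced by the 2,3-bis(benzyloxy)-4-oxocyclobut-2-en-1-yl group, epimer mixture at the cyclobutenone carbon (not isolated) | COc1cc(CC[C@H]2C[C@@H](O[Si](C)(C)C(C)(C)C)C[C@@H](C(=C)C3C(=O)C(OCc4ccccc4)=C3OCc3ccccc3)O2)ccc1OCc1ccccc1 | intermediate
26 | dienylketene from 25, ketene and vinyl termini cis on the central double bond (not isolated) | COc1cc(CC[C@H]2C[C@@H](O[Si](C)(C)C(C)(C)C)C[C@@H](C(=C)/C=C(OCc3ccccc3)\C(OCc3ccccc3)=C=O)O2)ccc1OCc1ccccc1 | intermediate
27 | 2,3-bis(benzyloxy)-5-(oxan-6-yl)cyclohexa-2,4-dien-1-one, keto tautomer of 28 (not isolated) | COc1cc(CC[C@H]2C[C@@H](O[Si](C)(C)C(C)(C)C)C[C@@H](C3=CC(OCc4ccccc4)=C(OCc4ccccc4)C(=O)C3)O2)ccc1OCc1ccccc1 | intermediate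
28 | (2S,4R,6S)-6-[3,4-bis(benzyloxy)-5-hydroxyphenyl]-2-{2-[4-(benzyloxy)-3-methoxyphenyl]ethyl}-4-[(tert-butyldimethylsilyl)oxy]oxane | COc1cc(CC[C@H]2C[C@@H](O[Si](C)(C)C(C)(C)C)C[C@@H](c3cc(OCc4ccccc4)c(OCc4ccccc4)c(O)c3)O2)ccc1OCc1ccccc1 | intermediate
29 | (2S,4R,6S)-6-[3,4-bis(benzyloxy)-5-methoxyphenyl]-2-{2-[4-(benzyloxy)-3-methoxyphenyl]ethyl}-4-[(tert-butyldimethylsilyl)oxy]oxane | COc1cc(CC[C@H]2C[C@@H](O[Si](C)(C)C(C)(C)C)C[C@@H](c3cc(OCc4ccccc4)c(OCc4ccccc4)c(OC)c3)O2)ccc1OCc1ccccc1 | intermediate
30 | (2S,4R,6S)-2-[3,4-bis(benzyloxy)-5-methoxyphenyl]-6-{2-[4-(benzyloxy)-3-methoxyphenyl]ethyl}oxan-4-ol | COc1cc(CC[C@H]2C[C@@H](O)C[C@@H](c3cc(OCc4ccccc4)c(OCc4ccccc4)c(OC)c3)O2)ccc1OCc1ccccc1 | intermediate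
31 | 5-[(2S,4R,6S)-4-hydroxy-6-[2-(4-hydroxy-3-methoxyphenyl)ethyl]oxan-2-yl]-3-methoxybenzene-1,2-diol | COc1cc(CC[C@H]2C[C@@H](O)C[C@@H](c3cc(O)c(O)c(OC)c3)O2)ccc1O | target

Total step count: 18.
Longest linear sequence: 15 steps (steps 1–11, then 15–18). Steps 12–14 form the short convergent branch.

Steps most likely to fail

1. Step 15.
- What may go wrong: transfer of the hindered, branched alkenyl group from tin may be slower than thermal or palladium-induced decay of the chloride. Tin may also be lost by protonolysis. In either case bond B1–B2 never forms.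
- Fallback: the benzannulation is given up and ring B is brought in ready-made.
  - Commercial 5-bromo-2-hydroxy-3-methoxybenzaldehyde (COc1cc(Br)cc(C=O)c1O) undergoes Dakin oxidation (H2O2, NaOH) to 5-bromo-3-methoxybenzene-1,2-diol F1.
  - Double Williamson benzylation (BnBr, K2CO3, DMF) gives 1,2-bis(benzyloxy)-5-bromo-3-methoxybenzene F2.
  - Bromine–lithium exchange (n-BuLi, THF, −78 °C) gives [3,4-bis(benzyloxy)-5-methoxyphenyl]lithium F3.
  - F3 adds to lactone 13 to give, after an AcOH quench, the aryl lactol F4.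
  - Silane reduction (Et3SiH, BF3·OEt2, −78 °C) with axial hydride delivery, as in step 9, gives the all-cis aryl oxane.
- This path sets out from 13 and comes back to the route at 29.

2. Step 14.
- What may go wrong: the activated alkoxyphosphonium salt, or the chloride itself, may ionise. Allylic transposition and removal of a benzyl group by chloride would then collapse the bis(enol ether) during chlorination or on standing.
- Fallback: the halide is avoided altogether. Alcohol 23 is acetylated (Ac2O, pyridine, CH2Cl2, 0 °C) to 2,3-bis(benzyloxy)-4-oxocyclobut-2-en-1-yl acetate F5, which ionises far less readily. F5 is coupled with stannane 20 under the conditions established for allylic acetates and alkenylstannanes (Pd2(dba)3, LiCl, DMF, rt to 50 °C). Heating in dioxane then carries 25 on through 26 and 27.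
- This path sets out from 23 and comes back at 28.

3. Step 11.
- What may go wrong: regiocontrol may be poor, with part of the tin delivered to the terminal alkyne carbon. That would later misplace the oxane on ring B, and the two isomers are hard to separate.
- Fallback: hydrostannation is replaced by stannylcupration with in situ protonation. Alkyne 19 is treated with Me3SnCu·SMe2 (from Me3SnSnMe3, MeLi and CuBr·SMe2) and MeOH in THF at −63 °C. Under these conditions the kinetically formed adduct with tin on the internal carbon is trapped by the proton source. The product is (2S,4R,6S)-2-{2-[4-(benzyloxy)-3-methoxyphenyl]ethyl}-4-[(tert-butyldimethylsilyl)oxy]-6-[1-(trimethylstannyl)ethenyl]oxane F6. F6 takes the place of 20 in the coupling with 24, where the smaller tin group should also transmetallate faster.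
- This path sets out from 19 and comes back at 28.

Further compounds
F1 | step 15 | 5-bromo-3-methoxybenzene-1,2-diol | COc1cc(Br)cc(O)c1O
F2 | step 15 | 1,2-bis(benzyloxy)-5-bromo-3-methoxybenzene | COc1cc(Br)cc(OCc2ccccc2)c1OCc1ccccc1
F3 | step 15 | [3,4-bis(benzyloxy)-5-methoxyphenyl]lithium | COc1cc([Li])cc(OCc2ccccc2)c1OCc1ccccc1
F4 | step 15 | (4R,6S)-2-[3,4-bis(benzyloxy)-5-methoxyphenyl]-6-{2-[4-(benzyloxy)-3-methoxyphenyl]ethyl}-4-[(tert-butyldimethylsilyl)oxy]oxan-2-ol, anomer mixture | COc1cc(CC[C@H]2C[C@@H](O[Si](C)(C)C(C)(C)C)CC(O)(c3cc(OCc4ccccc4)c(OCc4ccccc4)c(OC)c3)O2)ccc1OCc1ccccc1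
F5 | step 14 | 2,3-bis(benzyloxy)-4-oxocyclobut-2-en-1-yl acetate, racemic | CC(=O)OC1C(=O)C(OCc2ccccc2)=C1OCc1ccccc1
F6 | step 11 | (2S,4R,6S)-2-{2-[4-(benzyloxy)-3-methoxyphenyl]ethyl}-4-[(tert-butyldimethylsilyl)oxy]-6-[1-(trimethylstannyl)ethenyl]oxane | COc1cc(CC[C@H]2C[C@@H](O[Si](C)(C)C(C)(C)C)C[C@@H](C(=C)[Sn](C)(C)C)O2)ccc1OCc1ccccc1
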